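**Plan**

1. Retrosynthesis: the base-labile C3–H centre is traced back to a C3=C4 enol silyl ether; the acid and the C5–OH are tied up as a dihydrocoumarin lactone (temporary ring) and the prenyl group is carried as allyl. The C4–C4a and C2–C3 bonds are then cut together, giving aryl vinyl ether 8 and siloxyalkyne 12; 8 goes back to 5,7-dihydroxycoumarin.
2. Forward: ring A and the lactone ring are bought as the coumarin. The allyl group is placed by a Claisen shift and the pentyl group by conjugate addition. Ring C (the pyranone of the chromanone) is closed last by a formal [4+2], followed by cross-metathesis, lactone opening and protonation.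
3. Enabling feature (chromanone numbering): on ring A the only unsubstituted carbon, C4a, lies ortho to the ether oxygen O1 and para to the C7 methoxy group. O1(+)=C2, generated from the vinyl ether, together with C8a=C4a is therefore a cationic 2-oxadiene that takes up the C3≡C4 unit of the alkyne.
4. Stereochemistry: the side-chain centre comes from a Cu-catalysed asymmetric conjugate addition to the coumarin. C2 comes from a chiral anion-binding catalyst in the annulation. C3 (cis) comes from kinetic protonation anti to the C2 methyl in the last step.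

Key step: step 9

Remark (assumption): the sense of induction of the two catalyst-controlled steps (5 and 9) is not predicted here; the catalyst antipode that gives the drawn 4R and 2S centres is to be chosen in a pilot run.

**Route**

Step 1
Reactants: 1 5,7-dihydroxycoumarin
Product: 2 5-hydroxy-7-(triisopropylsilyloxy)coumarin
Conditions: TIPSCl (1.05 equiv), imidazole, DMF, 0 °C
Reagents that add atoms: triisopropylsilyl chloride, CC(C)[Si](Cl)(C(C)C)C(C)C
Why: regioselective silylation of a diphenol; the 7-OH is the more acidic and less hindered hydroxyl (the 5-OH is peri to C4–H), so the bulky silyl group should go there.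

Step 2
Reactants: 2 5-hydroxy-7-(triisopropylsilyloxy)coumarin
Product: 3 5-(allyloxy)-7-(triisopropylsilyloxy)coumarin
Conditions: allyl alcohol, PPh3, DIAD, THF, 0 °C to rt
Reagents that add atoms: allyl alcohol, C=CCO
Why: Mitsunobu etherification of the remaining phenol under neutral conditions, which avoids the phenoxide-induced silyl migration that a carbonate base could cause.

Step 3
Reactants: 3 5-(allyloxy)-7-(triisopropylsilyloxy)coumarin
Product: 4 6-allyl-5-hydroxy-7-(triisopropylsilyloxy)coumarin
Conditions: PhNEt2, 190 °C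
Reagents that add atoms: none
Why: aromatic Claisen rearrangement; the [3,3] shift from O5 can only end at C6 because the other ortho position is the ring-fusion carbon, and tautomerisation restores the phenol.

Step 4
Reactants: 4 6-allyl-5-hydroxy-7-(triisopropylsilyloxy)coumarin
Product: 5 6-allyl-5-methoxy-7-(triisopropylsilyloxy)coumarin
Conditions: MeOH, PPh3, DIAD, THF, 0 °C to rt
Reagents that add atoms: methanol, CO
Why: Mitsunobu O-methylation of the hindered phenol, again without base so that the aryl silyl ether stays in place.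

Step 5
Reactants: 5 6-allyl-5-methoxy-7-(triisopropylsilyloxy)coumarin
Product: 6 (4R)-6-allyl-5-methoxy-4-pentyl-7-(triisopropylsilyloxy)chroman-2-one
Conditions: n-C5H11MgBr (1.5 equiv), CuBr·SMe2 (5 mol%), Josiphos-type ferrocenyl bisphosphine (6 mol%), CH2Cl2, −75 °C; aq. NH4Cl
Reagents that add atoms: pentylmagnesium bromide, CCCCC[Mg]Br
Why: Cu-catalysed asymmetric conjugate addition of a Grignard reagent to a coumarin; the chiral Cu–bisphosphine complex delivers the pentyl group to one face of C4 of the s-trans-locked enoate and so sets the 4R centre (catalyst control).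

Step 6
Reactants: 6 (4R)-6-allyl-5-methoxy-4-pentyl-7-(triisopropylsilyloxy)chroman-2-one
Product: 7 (4R)-6-allyl-7-hydroxy-5-methoxy-4-pentylchroman-2-one
Conditions: TBAF, AcOH, THF, 0 °C
Reagents that add atoms: none
Why: buffered fluoride cleavage of the aryl silyl ether; the lactone, the allyl group and the benzylic centre are untouched under these near-neutral conditions.

Step 7
Reactants: 7 (4R)-6-allyl-7-hydroxy-5-methoxy-4-pentylchroman-2-one
Product: 8 (4R)-6-allyl-5-methoxy-4-pentyl-7-(vinyloxy)chroman-2-one
Conditions: 2,4,6-trivinylcyclotriboroxane–pyridine complex, Cu(OAc)2, pyridine, CH2Cl2, rt, air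
Reagents that add atoms: 2,4,6-trivinylcyclotriboroxane–pyridine complex, C=CB1OB(C=C)OB(C=C)O1.c1ccncc1
Why: Chan–Lam-type O-vinylation of a phenol at room temperature, which tolerates the lactone and does not isomerise the allyl group.

Step 8
Reactants: 9 propyne
Product: 12 triisopropyl(prop-1-yn-1-yloxy)silane, via prop-1-ynyllithium 10 (not isolated), via lithium prop-1-yn-1-olate 11 (not isolated)
Conditions: n-BuLi, THF, −78 °C; t-BuOOLi (from t-BuOOH and LiN(SiMe3)2), −78 to 0 °C; TIPSOTf, −78 °C to rt
Reagents that add atoms: tert-butyl hydroperoxide, CC(C)(C)OO; triisopropylsilyl trifluoromethanesulfonate, CC(C)[Si](OS(=O)(=O)C(F)(F)F)(C(C)C)C(C)C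
Why: electrophilic oxygen transfer from lithium tert-butyl peroxide to the lithium acetylide gives the ynolate, which is O-silylated by the silyl triflate (the standard route to 1-siloxy-1-alkynes).

Step 9
Reactants: 8 (4R)-6-allyl-5-methoxy-4-pentyl-7-(vinyloxy)chroman-2-one; 12 triisopropyl(prop-1-yn-1-yloxy)silane
Product: 14 (4R,8S)-6-allyl-5-methoxy-8,9-dimethyl-4-pentyl-10-(triisopropylsilyloxy)-3,4-dihydro-2H,8H-pyrano[2,3-f]chromen-2-one, via 1-chloroethyl ether 13 (not isolated)
Conditions: HCl (1.0 equiv, 2 M in Et2O), CH2Cl2/t-BuOMe, −78 °C; then 2,6-di-tert-butyl-4-methylpyridine (1.2 equiv), chiral tert-leucine-derived amido-thiourea (10 mol%), 12 (1.5 equiv, slow addition), −78 to −40 °C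
Reagents that add atoms: none
Why: Proposed new method: HCl adds in the Markovnikov sense to the vinyl ether to give chloro ether 13; the chiral thiourea binds its chloride and leaves the E-configured aryl oxocarbenium ion O1(+)=C2 as a contact ion pair; the methyl-bearing carbon of siloxyalkyne 12 attacks C2 (C2–C3 bond); and the silyl ketenium ion so formed is captured by C4a of ring A (C4–C4a bond), the proton going to the hindered pyridine. The closest known reaction types are the oxa-Povarov formal [4+2] of aryl oxocarbenium ions with alkenes, the thiourea-catalysed addition of silyl ketene acetals to α-chloro ethers, and the acid-triggered carbocyclisation of siloxyalkynes onto arenes; their union with a siloxyalkyne as the 2π partner is new. Ring C is closed by a 6-exo-dig Friedel–Crafts attack of C4a on the ketenium carbon (the C=O(+) π bond that is consumed lies outside the new ring, the retained C3=C4 bond inside it). The C2 centre is set by the catalyst, whose chloride-bound chiral anion shields one face of the planar oxocarbenium ion; because the remote 4R lactone centre is already fixed, the unwanted C2 epimer is a diastereomer that can be removed, and C3 stays sp2. Regiochemistry needs no control because C4a is the only unsubstituted ring carbon (C8 carries the allyl group) and is ortho to O1 and para to the methoxy group; chemoselectivity over the allyl group rests on the far higher nucleophilicity of the siloxyalkyne, which is why the prenyl group is carried as allyl and why the hindered pyridine is present to keep free HCl away from 12.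

Step 10
Reactants: 14 (4R,8S)-6-allyl-5-methoxy-8,9-dimethyl-4-pentyl-10-(triisopropylsilyloxy)-3,4-dihydro-2H,8H-pyrano[2,3-f]chromen-2-one
Product: 15 (4R,8S)-5-methoxy-8,9-dimethyl-6-(3-methylbut-2-en-1-yl)-4-pentyl-10-(triisopropylsilyloxy)-3,4-dihydro-2H,8H-pyrano[2,3-f]chromen-2-one
Conditions: second-generation Grubbs catalyst (5 mol%), 2-methyl-2-butene/CH2Cl2, 40 °C
Reagents that add atoms: 2-methyl-2-butene, CC=C(C)C
Why: olefin cross-metathesis converts the terminal allyl group into prenyl, while the tetrasubstituted enol ether double bond is too hindered to take part.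

Step 11
Reactants: 15 (4R,8S)-5-methoxy-8,9-dimethyl-6-(3-methylbut-2-en-1-yl)-4-pentyl-10-(triisopropylsilyloxy)-3,4-dihydro-2H,8H-pyrano[2,3-f]chromen-2-one
Product: 16 (3R)-3-[(2S)-5-hydroxy-7-methoxy-2,3-dimethyl-8-(3-methylbut-2-en-1-yl)-4-(triisopropylsilyloxy)-2H-chromen-6-yl]octanoic acid
Conditions: LiOH (2.5 equiv), THF/H2O, 0 °C; AcOH to pH 5; crude product used directly
Reagents that add atoms: lithium hydroxide, [Li+].[OH-]
Why: saponification of the aryl lactone frees the acid and the C5 phenol while C3 is still sp2, so no centre is base-labile; the hindered silyl enol ether should resist LiOH at 0 °C, and silyl transfer to the phenoxide is disfavoured because it would trade a phenoxide for a ketone enolate.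

Step 12
Reactants: 16 (3R)-3-[(2S)-5-hydroxy-7-methoxy-2,3-dimethyl-8-(3-methylbut-2-en-1-yl)-4-(triisopropylsilyloxy)-2H-chromen-6-yl]octanoic acid
Product: 17 (3R)-3-[(2S,3R)-5-hydroxy-7-methoxy-2,3-dimethyl-8-(3-methylbut-2-en-1-yl)-4-oxochroman-6-yl]octanoic acid
Conditions: TBAF, AcOH (excess), THF, −78 to −20 °C; pH 7 buffer
Reagents that add atoms: none
Why: diastereoselective kinetic protonation of an enolate released from its silyl enol ether; A(1,2) strain places the C2 methyl pseudoaxial, AcOH protonates C3 on the opposite face, the new C3–H is therefore trans to the C2 methyl and the two methyl groups end up cis (2S,3R), with the buffer preventing equilibration to the trans isomer.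

**Compound list**

1 | 5,7-dihydroxycoumarin | O=c1ccc2c(O)cc(O)cc2o1 | starting material
2 | 5-hydroxy-7-(triisopropylsilyloxy)coumarin | O=c1ccc2c(O)cc(O[Si](C(C)C)(C(C)C)C(C)C)cc2o1 | intermediate
3 | 5-(allyloxy)-7-(triisopropylsilyloxy)coumarin | O=c1ccc2c(OCC=C)cc(O[Si](C(C)C)(C(C)C)C(C)C)cc2o1 | intermediate
4 | 6-allyl-5-hydroxy-7-(triisopropylsilyloxy)coumarin | O=c1ccc2c(O)c(CC=C)c(O[Si](C(C)C)(C(C)C)C(C)C)cc2o1 | intermediate
5 | 6-allyl-5-methoxy-7-(triisopropylsilyloxy)coumarin | O=c1ccc2c(OC)c(CC=C)c(O[Si](C(C)C)(C(C)C)C(C)C)cc2o1 | intermediate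
6 | (4R)-6-allyl-5-methoxy-4-pentyl-7-(triisopropylsilyloxy)chroman-2-one | CCCCC[C@@H]1CC(=O)Oc2cc(O[Si](C(C)C)(C(C)C)C(C)C)c(CC=C)c(OC)c21 | intermediate
7 | (4R)-6-allyl-7-hydroxy-5-methoxy-4-pentylchroman-2-one | CCCCC[C@@H]1CC(=O)Oc2cc(O)c(CC=C)c(OC)c21 | intermediate
8 | (4R)-6-allyl-5-methoxy-4-pentyl-7-(vinyloxy)chroman-2-one | CCCCC[C@@H]1CC(=O)Oc2cc(OC=C)c(CC=C)c(OC)c21 | intermediate
9 | propyne | CC#C | starting material
10 | prop-1-ynyllithium | CC#C[Li] | intermediate
11 | lithium prop-1-yn-1-olate | CC#CO[Li] | intermediate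
12 | triisopropyl(prop-1-yn-1-yloxy)silane | CC#CO[Si](C(C)C)(C(C)C)C(C)C | intermediate
13 | (4R)-6-allyl-7-(1-chloroethoxy)-5-methoxy-4-pentylchroman-2-one, both epimers at the CHCl carbon | CCCCC[C@@H]1CC(=O)Oc2cc(OC(C)Cl)c(CC=C)c(OC)c21 | intermediate
14 | (4R,8S)-6-allyl-5-methoxy-8,9-dimethyl-4-pentyl-10-(triisopropylsilyloxy)-3,4-dihydro-2H,8H-pyrano[2,3-f]chromen-2-one (allyl enol silyl ether lactone) | CCCCC[C@@H]1CC(=O)Oc2c1c(OC)c(CC=C)c1O[C@@H](C)C(C)=C(O[Si](C(C)C)(C(C)C)C(C)C)c12 | intermediate
15 | (4R,8S)-5-methoxy-8,9-dimethyl-6-(3-methylbut-2-en-1-yl)-4-pentyl-10-(triisopropylsilyloxy)-3,4-dihydro-2H,8H-pyrano[2,3-f]chromen-2-one (prenyl enol silyl ether lactone) | CCCCC[C@@H]1CC(=O)Oc2c1c(OC)c(CC=C(C)C)c1O[C@@H](C)C(C)=C(O[Si](C(C)C)(C(C)C)C(C)C)c12 | intermediate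
16 | (3R)-3-[(2S)-5-hydroxy-7-methoxy-2,3-dimethyl-8-(3-methylbut-2-en-1-yl)-4-(triisopropylsilyloxy)-2H-chromen-6-yl]octanoic acid | CCCCC[C@H](CC(=O)O)c1c(O)c2c(c(CC=C(C)C)c1OC)O[C@@H](C)C(C)=C2O[Si](C(C)C)(C(C)C)C(C)C | intermediate
17 | (3R)-3-[(2S,3R)-5-hydroxy-7-methoxy-2,3-dimethyl-8-(3-methylbut-2-en-1-yl)-4-oxochroman-6-yl]octanoic acid | CCCCC[C@H](CC(=O)O)c1c(O)c2c(c(CC=C(C)C)c1OC)O[C@@H](C)[C@@H](C)C2=O | target

**Step count**

Total steps: 12. Longest linear sequence: 11 (steps 1–7 and 9–12, from 1); step 8 is a one-step side branch.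

**Steps most likely to fail**

Step 9 (Proposed new method). The chloro ether may ionise without tight chiral ion pairing, giving poor facial selectivity at C2. Liberated HCl may protonate the siloxyalkyne, or the oxocarbenium ion may be lost to intermolecular Friedel–Crafts alkylation. The fallback uses known chemistry and builds ring C through the O1–C2 and C4–C4a bonds instead. It sets out from phenol 7. Fráter–Seebach methylation of commercial tert-butyl (R)-3-hydroxybutanoate gives tert-butyl (2R,3R)-3-hydroxy-2-methylbutanoate F1. Mitsunobu etherification of 7 with F1 (PPh3, DIAD, toluene; inversion at the carbinol carbon) gives tert-butyl (2R,3S)-3-{[(4R)-6-allyl-5-methoxy-2-oxo-4-pentylchroman-7-yl]oxy}-2-methylbutanoate F2. TFA in CH2Cl2 at 0 °C frees the acid (2R,3S)-3-{[(4R)-6-allyl-5-methoxy-2-oxo-4-pentylchroman-7-yl]oxy}-2-methylbutanoic acid F3. Conversion to the acid chloride ((COCl)2, cat. DMF) and intramolecular Friedel–Crafts acylation with SnCl4 at −78 °C at the one free ring position give (4R,8S,9R)-6-allyl-5-methoxy-8,9-dimethyl-4-pentyl-3,4,8,9-tetrahydro-2H,10H-pyrano[2,3-f]chromene-2,10-dione F4. Soft enolisation with TIPSOTf/Et3N then returns the route to 14.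

Step 5. The electron-rich, peri-substituted coumarin may be slow to accept the Grignard reagent, or the chiral copper complex may discriminate its faces poorly. The fallback replaces asymmetric catalysis by a classical resolution and sets out from 5. An achiral copper-catalysed addition (n-C5H11MgBr, CuI, TMSCl, THF, −40 °C) gives racemic 6-allyl-5-methoxy-4-pentyl-7-(triisopropylsilyloxy)chroman-2-one F5. Aminolysis with (S)-1-phenylethylamine and separation of the diastereomeric hydroxy amides give (3R)-3-[3-allyl-6-hydroxy-2-methoxy-4-(triisopropylsilyloxy)phenyl]-N-[(1S)-1-phenylethyl]octanamide F6. Acid-promoted relactonisation (TsOH, toluene, 80 °C) expels the amine and returns the route to 6.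

Step 12. The free phenol and carboxylic acid may deliver the proton to either face of the enolate, or the silyl group may transfer early, so that facial selectivity at C3 is lost. The fallback sets the C3 centre on the rigid lactone instead and opens the ring afterwards without base; it sets out from 15. TBAF/AcOH at −78 °C gives (4R,8S,9R)-5-methoxy-8,9-dimethyl-6-(3-methylbut-2-en-1-yl)-4-pentyl-3,4,8,9-tetrahydro-2H,10H-pyrano[2,3-f]chromene-2,10-dione F7. Hydrolysis of the activated aryl lactone with Me3SnOH in 1,2-dichloroethane at 60 °C, followed by a mildly acidic work-up, then gives 17.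

**Further compounds**

F1 | step 9 | tert-butyl (2R,3R)-3-hydroxy-2-methylbutanoate | C[C@@H](O)[C@@H](C)C(=O)OC(C)(C)C
F2 | step 9 | tert-butyl (2R,3S)-3-{[(4R)-6-allyl-5-methoxy-2-oxo-4-pentylchroman-7-yl]oxy}-2-methylbutanoate | CCCCC[C@@H]1CC(=O)Oc2cc(O[C@@H](C)[C@@H](C)C(=O)OC(C)(C)C)c(CC=C)c(OC)c21
F3 | step 9 | (2R,3S)-3-{[(4R)-6-allyl-5-methoxy-2-oxo-4-pentylchroman-7-yl]oxy}-2-methylbutanoic acid | CCCCC[C@@H]1CC(=O)Oc2cc(O[C@@H](C)[C@@H](C)C(=O)O)c(CC=C)c(OC)c21
F4 | step 9 | (4R,8S,9R)-6-allyl-5-methoxy-8,9-dimethyl-4-pentyl-3,4,8,9-tetrahydro-2H,10H-pyrano[2,3-f]chromene-2,10-dione | CCCCC[C@@H]1CC(=O)Oc2c1c(OC)c(CC=C)c1O[C@@H](C)[C@@H](C)C(=O)c12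
F5 | step 5 | racemic 6-allyl-5-methoxy-4-pentyl-7-(triisopropylsilyloxy)chroman-2-one | CCCCCC1CC(=O)Oc2cc(O[Si](C(C)C)(C(C)C)C(C)C)c(CC=C)c(OC)c21
F6 | step 5 | (3R)-3-[3-allyl-6-hydroxy-2-methoxy-4-(triisopropylsilyloxy)phenyl]-N-[(1S)-1-phenylethyl]octanamide | CCCCC[C@H](CC(=O)N[C@@H](C)c1ccccc1)c1c(O)cc(O[Si](C(C)C)(C(C)C)C(C)C)c(CC=C)c1OC
F7 | step 12 | (4R,8S,9R)-5-methoxy-8,9-dimethyl-6-(3-methylbut-2-en-1-yl)-4-pentyl-3,4,8,9-tetrahydro-2H,10H-pyrano[2,3-f]chromene-2,10-dione | CCCCC[C@@H]1CC(=O)Oc2c1c(OC)c(CC=C(C)C)c1O[C@@H](C)[C@@H](C)C(=O)c12
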